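**Plan**

- The retrosynthesis first cuts the C–O bonds made by Thiele–Winter acetoxylation (the ring A hydroxyl and the B2 hydroxyl) and those made by phenol-to-quinone oxidation (the ring A carbonyl between the tether carbon and the methoxy carbon, and the B6 carbonyl). This leads back to a bis-arene: ring A a 3-hydroxy-5-methoxy-4-methylphenyl unit, ring B a 5-alkyl-2-methylresorcinol.
- Ring B is then cut at B3–B4 and B5–B6. Its methyl carbon B4 lies between the oxygenated carbons B3 and B5 and para to the tether carbon B1, which is the pattern a 3-alkylcyclobutenone (B1, B2, B3, B6) gives with a 1-siloxypropyne (B4, B5).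
- The cyclobutenone is cut to a terminal alkyne plus dichloroketene, the alkyne to an acetylide plus a thirteen-carbon bromide, and the tether at its benzylic C=C to commercial 3,5-dimethoxy-4-methylbenzaldehyde plus the ylide from 12-bromododecan-1-ol.
- Forward: ring A is bought intact, the chain is joined by Wittig reaction and hydrogenation, extended by two carbons, closed to the four-membered ring, and ring B arises in the benzannulation. Both rings are oxidised last.
- Ring A travels as its dimethyl ether, so no protecting group is needed. One of its two equivalent ethers is cleaved once ring B exists.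
- The target has no stereocentre. The only stereo-element on the way, the Wittig alkene, is removed by hydrogenation.

Key step: step 9

Remark: alkene 5 is taken on as a Z/E mixture (Z drawn) because the next step saturates it.

**Route**

Step 1
Reactants: 1 12-bromododecan-1-ol
Product: 2 (12-hydroxydodecyl)triphenylphosphonium bromide
Conditions: PPh3, MeCN, reflux
Reagents that add atoms: triphenylphosphine, c1ccc(cc1)P(c1ccccc1)c1ccccc1
Why: SN2 quaternisation of PPh3 by the primary bromide (phosphonium salt formation) should proceed cleanly beside the free hydroxyl, which does not compete at phosphorus.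

Step 2
Reactants: 2 (12-hydroxydodecyl)triphenylphosphonium bromide; 3 3,5-dimethoxy-4-methylbenzaldehyde
Product: 5 (Z)-13-(3,5-dimethoxy-4-methylphenyl)tridec-12-en-1-ol, via ylide alkoxide 4 (not isolated)
Conditions: NaN(SiMe3)2 (2 equiv per 2), THF, −78 → 0 °C; then 3, −78 → 25 °C; aq. NH4Cl
Reagents that add atoms: none
Why: Wittig olefination, in which two equivalents of base give the alkoxide ylide 4, a non-stabilised ylide that condenses with the unhindered aryl aldehyde, and the alkene geometry is of no consequence because the double bond is saturated next.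

Step 3
Reactants: 5 (Z)-13-(3,5-dimethoxy-4-methylphenyl)tridec-12-en-1-ol
Product: 6 13-(3,5-dimethoxy-4-methylphenyl)tridecan-1-ol
Conditions: H2 (1 atm), 10% Pd/C, EtOAc, 25 °C
Reagents that add atoms: none
Why: Heterogeneous catalytic hydrogenation saturates the disubstituted styrenyl alkene, and with no benzyl ether or halide in the molecule nothing else is reducible under these conditions.

Step 4
Reactants: 6 13-(3,5-dimethoxy-4-methylphenyl)tridecan-1-ol
Product: 7 5-(13-bromotridecyl)-1,3-dimethoxy-2-methylbenzene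
Conditions: CBr4, PPh3, CH2Cl2, 0 °C
Reagents that add atoms: tetrabromomethane, BrC(Br)(Br)Br
Why: Appel reaction, in which the alkoxyphosphonium ion is displaced by bromide in an SN2 step at the primary carbon under neutral conditions that leave the aryl ethers alone.

Step 5
Reactants: 7 5-(13-bromotridecyl)-1,3-dimethoxy-2-methylbenzene; 8 lithium acetylide–ethylenediamine complex
Product: 9 1,3-dimethoxy-2-methyl-5-(pentadec-14-yn-1-yl)benzene
Conditions: LiC≡CH·H2NCH2CH2NH2, DMSO, 15 → 25 °C
Reagents that add atoms: none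
Why: SN2 alkylation of an acetylide, for which the amine-complexed lithium acetylide in DMSO displaces primary bromides with little elimination and brings in the two carbons that become B1 and B6.

Step 6
Reactants: 9 1,3-dimethoxy-2-methyl-5-(pentadec-14-yn-1-yl)benzene; 10 trichloroacetyl chloride
Product: 12 4,4-dichloro-3-[13-(3,5-dimethoxy-4-methylphenyl)tridecyl]cyclobut-2-en-1-one, via dichloroketene 11 (not isolated)
Conditions: Zn–Cu couple, Et2O–DME, 25 °C, slow addition of 10
Reagents that add atoms: none
Why: Zinc dechlorinates the acid chloride to dichloroketene, which adds to the terminal alkyne in a thermal [2+2] ketene–alkyne cycloaddition with the ketene carbonyl carbon bonding to the terminal alkyne carbon, so the 3-alkyl-4,4-dichloro isomer should result, while DME ties up ZnCl2 and shields the electron-rich arene from acylation.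

Step 7
Reactants: 12 4,4-dichloro-3-[13-(3,5-dimethoxy-4-methylphenyl)tridecyl]cyclobut-2-en-1-one
Product: 13 3-[13-(3,5-dimethoxy-4-methylphenyl)tridecyl]cyclobut-2-en-1-one
Conditions: Zn dust, AcOH, TMEDA, EtOH, 0 → 25 °C
Reagents that add atoms: none
Why: Reductive dehalogenation of the α,α-dichloro ketone by zinc, with the AcOH–TMEDA buffer as proton source, removes both chlorines while avoiding acid- or base-induced opening or isomerisation of the strained enone.

Step 8
Reactants: 14 ethyl acetate; 15 dibromomethane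
Product: 18 triisopropyl(prop-1-yn-1-yloxy)silane, via dibromoenolate 16 (not isolated), via lithium ynolate 17 (not isolated)
Conditions: lithium 2,2,6,6-tetramethylpiperidide (2.2 equiv), 15, THF, −78 °C, then 14; n-BuLi, −78 → 25 °C; i-Pr3SiCl, −78 → 25 °C
Reagents that add atoms: chlorotriisopropylsilane, CC(C)[Si](Cl)(C(C)C)C(C)C
Why: Kowalski ynolate synthesis, in which LiCHBr2 adds to the ester, the derived dibromo enolate 16 undergoes bromine–lithium exchange and 1,2-shift of the methyl group to ynolate 17, and the bulky silyl chloride traps the ynolate at oxygen.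

Step 9
Reactants: 13 3-[13-(3,5-dimethoxy-4-methylphenyl)tridecyl]cyclobut-2-en-1-one; 18 triisopropyl(prop-1-yn-1-yloxy)silane
Product: 23 5-[13-(3,5-dimethoxy-4-methylphenyl)tridecyl]-2-methyl-3-[(triisopropylsilyl)oxy]phenol, via vinylketene 19 (not isolated), via vinylcyclobutenone 20 (not isolated), via dienylketene 21 (not isolated), via cyclohexadienone 22 (not isolated)
Conditions: 18 (1.5 equiv), toluene, 80 °C then 110 °C, Ar, sealed vessel
Reagents that add atoms: none
Why: Thermal four-electron electrocyclic opening of cyclobutenone 13 gives vinylketene 19, whose ketene C=C adds the siloxyalkyne in a regioselective [2+2] cycloaddition to vinylcyclobutenone 20, forming bonds B3–B4 and B5–B6. A second four-electron opening gives dienylketene 21, and six-electron electrocyclisation (bond B2–B3) followed by tautomerisation of dienone 22 delivers aromatic ring B; this is the Danheiser benzannulation in its siloxyalkyne form, a known route to resorcinol monosilyl ethers. Ring B is thus closed by a pericyclic 6π ring closure of a dienylketene and not by an ionic cyclisation. No stereocentre is formed. The step needs a single orientation in the [2+2] event, and the polarisation of the ynol ether secures it: its nucleophilic methyl-bearing carbon bonds to the electrophilic ketene carbonyl carbon, so the methyl group ends at B4 between B3–OH and B5–OSi and para to the tether carbon B1. Neutral heating leaves the aryl methyl ethers and the saturated tether untouched, and the excess of alkyne keeps the vinylketene from acylating the phenol as it forms.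

Step 10
Reactants: 23 5-[13-(3,5-dimethoxy-4-methylphenyl)tridecyl]-2-methyl-3-[(triisopropylsilyl)oxy]phenol
Product: 24 5-[13-(3,5-dimethoxy-4-methylphenyl)tridecyl]-2-methylbenzene-1,3-diol
Conditions: Bu4NF, THF, 0 °C; aq. NH4Cl
Reagents that add atoms: none
Why: Fluoride-mediated cleavage of an aryl silyl ether, driven by Si–F bond formation and loss of the phenoxide, to which the methyl ethers and the free phenol are inert.

Step 11
Reactants: 24 5-[13-(3,5-dimethoxy-4-methylphenyl)tridecyl]-2-methylbenzene-1,3-diol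
Product: 25 5-[13-(3-hydroxy-5-methoxy-4-methylphenyl)tridecyl]-2-methylbenzene-1,3-diol
Conditions: NaSEt (6 equiv), DMF, 140 °C, Ar; then 1 M HCl
Reagents that add atoms: none
Why: SN2 O-demethylation by ethanethiolate in hot DMF should stop after one of the two equivalent ring A ethers, because the aryl oxide formed makes the second ether a far poorer leaving group, and ring B carries no ether.

Step 12
Reactants: 25 5-[13-(3-hydroxy-5-methoxy-4-methylphenyl)tridecyl]-2-methylbenzene-1,3-diol
Product: 26 3-hydroxy-5-[13-(5-methoxy-4-methyl-3,6-dioxocyclohexa-1,4-dien-1-yl)tridecyl]-2-methylcyclohexa-2,5-diene-1,4-dione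
Conditions: (KSO3)2NO (5 equiv), KH2PO4 buffer, H2O–acetone–THF, 25 °C
Reagents that add atoms: potassium nitrosodisulfonate, [K+].[K+].[O]N(S(=O)(=O)[O-])S(=O)(=O)[O-]
Why: Teuber oxidation, in which each ring offers a phenol with a free para position, so ring A should become the methoxy-p-quinone (new carbonyl at the ring carbon between the tether carbon and the methoxy carbon) and the symmetrical ring B resorcinol the 2-hydroxy-p-quinone (new carbonyl at B6).

Step 13
Reactants: 26 3-hydroxy-5-[13-(5-methoxy-4-methyl-3,6-dioxocyclohexa-1,4-dien-1-yl)tridecyl]-2-methylcyclohexa-2,5-diene-1,4-dione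
Product: 27 3-[13-(2,3,6-triacetoxy-5-methoxy-4-methylphenyl)tridecyl]-6-methylbenzene-1,2,4,5-tetrayl tetraacetate
Conditions: Ac2O, BF3·OEt2 (cat.), 25 → 40 °C
Reagents that add atoms: acetic anhydride, CC(=O)OC(C)=O
Why: Thiele–Winter acetoxylation, in which the ring B hydroxyl is acetylated first, Lewis-acid-activated conjugate addition of acetate can only take place at the single unsubstituted quinone carbon of each ring (in ring A the carbon next to the tether carbon, in ring B the carbon B2), and the hydroquinones formed are trapped as acetates.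

Step 14
Reactants: 27 3-[13-(2,3,6-triacetoxy-5-methoxy-4-methylphenyl)tridecyl]-6-methylbenzene-1,2,4,5-tetrayl tetraacetate
Product: 29 2,5-dihydroxy-3-[13-(2-hydroxy-5-methoxy-4-methyl-3,6-dioxocyclohexa-1,4-dien-1-yl)tridecyl]-6-methylcyclohexa-2,5-diene-1,4-dione, via leuco heptaphenol 28 (not isolated)
Conditions: K2CO3, MeOH (degassed), Ar, 25 °C; then air (O2); then 1 M HCl
Reagents that add atoms: none
Why: Base-mediated transesterification of the seven aryl acetates under exclusion of air gives leuco compound 28, in which the methyl ether is an ordinary aryl ether and is not hydrolysed, and its two hydroxyhydroquinone rings then autoxidise to the stable 2-hydroxy- and 2,5-dihydroxy-1,4-benzoquinones.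

**Compound list**

1 | 12-bromododecan-1-ol | OCCCCCCCCCCCCBr | starting material
2 | (12-hydroxydodecyl)triphenylphosphonium bromide | [Br-].OCCCCCCCCCCCC[P+](c1ccccc1)(c1ccccc1)c1ccccc1 | intermediate
3 | 3,5-dimethoxy-4-methylbenzaldehyde | COc1cc(C=O)cc(OC)c1C | starting material
4 | sodium 12-(triphenyl-λ5-phosphanylidene)dodecan-1-olate (ylide alkoxide) | [Na+].[O-]CCCCCCCCCCCC=P(c1ccccc1)(c1ccccc1)c1ccccc1 | intermediate
5 | (Z)-13-(3,5-dimethoxy-4-methylphenyl)tridec-12-en-1-ol (E isomer carried along) | OCCCCCCCCCCC/C=C\c1cc(OC)c(C)c(OC)c1 | intermediate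
6 | 13-(3,5-dimethoxy-4-methylphenyl)tridecan-1-ol | OCCCCCCCCCCCCCc1cc(OC)c(C)c(OC)c1 | intermediate
7 | 5-(13-bromotridecyl)-1,3-dimethoxy-2-methylbenzene | BrCCCCCCCCCCCCCc1cc(OC)c(C)c(OC)c1 | intermediate
8 | lithium acetylide–ethylenediamine complex | [Li+].[C-]#C.NCCN | starting material
9 | 1,3-dimethoxy-2-methyl-5-(pentadec-14-yn-1-yl)benzene | C#CCCCCCCCCCCCCCc1cc(OC)c(C)c(OC)c1 | intermediate
10 | trichloroacetyl chloride | ClC(=O)C(Cl)(Cl)Cl | starting material
11 | dichloroketene | ClC(Cl)=C=O | intermediate
12 | 4,4-dichloro-3-[13-(3,5-dimethoxy-4-methylphenyl)tridecyl]cyclobut-2-en-1-one | O=C1C=C(CCCCCCCCCCCCCc2cc(OC)c(C)c(OC)c2)C1(Cl)Cl | intermediate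
13 | 3-[13-(3,5-dimethoxy-4-methylphenyl)tridecyl]cyclobut-2-en-1-one | O=C1C=C(CCCCCCCCCCCCCc2cc(OC)c(C)c(OC)c2)C1 | intermediate
14 | ethyl acetate | CCOC(C)=O | starting material
15 | dibromomethane | BrCBr | starting material
16 | lithium 1,1-dibromoprop-1-en-2-olate | [Li+].[O-]C(C)=C(Br)Br | intermediate
17 | lithium prop-1-yn-1-olate | [Li+].CC#C[O-] | intermediate
18 | triisopropyl(prop-1-yn-1-yloxy)silane | CC#CO[Si](C(C)C)(C(C)C)C(C)C | intermediate
19 | 16-(3,5-dimethoxy-4-methylphenyl)-3-methylidenehexadec-1-en-1-one (vinylketene) | O=C=CC(=C)CCCCCCCCCCCCCc1cc(OC)c(C)c(OC)c1 | intermediate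
20 | 4-[15-(3,5-dimethoxy-4-methylphenyl)pentadec-1-en-2-yl]-2-methyl-3-[(triisopropylsilyl)oxy]cyclobut-2-en-1-one (racemic) | O=C1C(C)=C(O[Si](C(C)C)(C(C)C)C(C)C)C1C(=C)CCCCCCCCCCCCCc1cc(OC)c(C)c(OC)c1 | intermediate
21 | (3E)-18-(3,5-dimethoxy-4-methylphenyl)-2-methyl-5-methylidene-3-[(triisopropylsilyl)oxy]octadeca-1,3-dien-1-one (dienylketene, ketene and vinyl termini cis) | O=C=C(C)/C(O[Si](C(C)C)(C(C)C)C(C)C)=C\C(=C)CCCCCCCCCCCCCc1cc(OC)c(C)c(OC)c1 | intermediate
22 | 5-[13-(3,5-dimethoxy-4-methylphenyl)tridecyl]-2-methyl-3-[(triisopropylsilyl)oxy]cyclohexa-2,4-dien-1-one | O=C1CC(CCCCCCCCCCCCCc2cc(OC)c(C)c(OC)c2)=CC(O[Si](C(C)C)(C(C)C)C(C)C)=C1C | intermediate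
23 | 5-[13-(3,5-dimethoxy-4-methylphenyl)tridecyl]-2-methyl-3-[(triisopropylsilyl)oxy]phenol | Cc1c(O)cc(CCCCCCCCCCCCCc2cc(OC)c(C)c(OC)c2)cc1O[Si](C(C)C)(C(C)C)C(C)C | intermediate
24 | 5-[13-(3,5-dimethoxy-4-methylphenyl)tridecyl]-2-methylbenzene-1,3-diol | Cc1c(O)cc(CCCCCCCCCCCCCc2cc(OC)c(C)c(OC)c2)cc1O | intermediate
25 | 5-[13-(3-hydroxy-5-methoxy-4-methylphenyl)tridecyl]-2-methylbenzene-1,3-diol | Cc1c(O)cc(CCCCCCCCCCCCCc2cc(O)c(C)c(OC)c2)cc1O | intermediate
26 | 3-hydroxy-5-[13-(5-methoxy-4-methyl-3,6-dioxocyclohexa-1,4-dien-1-yl)tridecyl]-2-methylcyclohexa-2,5-diene-1,4-dione | COC1=C(C)C(=O)C=C(CCCCCCCCCCCCCC2=CC(=O)C(C)=C(O)C2=O)C1=O | intermediate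
27 | 3-[13-(2,3,6-triacetoxy-5-methoxy-4-methylphenyl)tridecyl]-6-methylbenzene-1,2,4,5-tetrayl tetraacetate | COc1c(C)c(OC(C)=O)c(OC(C)=O)c(CCCCCCCCCCCCCc2c(OC(C)=O)c(OC(C)=O)c(C)c(OC(C)=O)c2OC(C)=O)c1OC(C)=O | intermediate
28 | 3-methyl-6-[13-(2,3,6-trihydroxy-5-methoxy-4-methylphenyl)tridecyl]benzene-1,2,4,5-tetrol | COc1c(C)c(O)c(O)c(CCCCCCCCCCCCCc2c(O)c(O)c(C)c(O)c2O)c1O | intermediate
29 | 2,5-dihydroxy-3-[13-(2-hydroxy-5-methoxy-4-methyl-3,6-dioxocyclohexa-1,4-dien-1-yl)tridecyl]-6-methylcyclohexa-2,5-diene-1,4-dione | COC1=C(C)C(=O)C(O)=C(CCCCCCCCCCCCCC2=C(O)C(=O)C(C)=C(O)C2=O)C1=O | target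

**Step count and risks**

Total step count: 14. Longest linear sequence: 13 steps (steps 1–7 and 9–14; step 8 is a one-step branch).

Steps most likely to fail, most uncertain first:

(a) Step 13. The acid-catalysed conjugate addition of acetate may stall on these trisubstituted, donor-substituted quinones, or only one of the two rings may be carried through, which would leave mixtures of partly acetoxylated material. The fallback replaces acetoxylation by halogenation and substitution and sets out from 26. Bromine (Br2, AcOH–CHCl3, 25 °C) should add to the one unsubstituted quinone C=C–H of each ring and lose HBr, giving 2-bromo-3-[13-(2-bromo-5-methoxy-4-methyl-3,6-dioxocyclohexa-1,4-dien-1-yl)tridecyl]-5-hydroxy-6-methylcyclohexa-2,5-diene-1,4-dione F1. Its two vinylogous acyl bromides should then be displaced by hydroxide in an addition–elimination (aq. KOH, THF, 0 → 25 °C, then HCl). The bromine-bearing carbon is the more electrophilic site and bromide the better leaving group, and the hydroxyquinone anion formed in ring A then shields the methoxy group from further attack. The route is rejoined at target 29, bypassing 27 and 28.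

(b) Step 9. The vinylketene may be lost by dimerisation or by acylating the phenol as it forms, the cascade may halt at the vinylcyclobutenone, or the siloxyalkyne may rearrange on heating before it is captured. The fallback builds ring B by a classical Michael–Claisen sequence and sets out from bromide 7. The Grignard reagent of 7 (Mg, THF) is formylated with DMF to 14-(3,5-dimethoxy-4-methylphenyl)tetradecanal F2. Wittig reaction with Ph3P=CHC(O)CH2CH3 (toluene, reflux) should give (E)-18-(3,5-dimethoxy-4-methylphenyl)octadec-4-en-3-one F3. Dimethyl malonate and NaOMe in refluxing MeOH should add in Michael fashion and close by Claisen condensation through the ethyl ketone methylene to methyl 6-[13-(3,5-dimethoxy-4-methylphenyl)tridecyl]-3-methyl-2,4-dioxocyclohexane-1-carboxylate F4. Saponification and acid decarboxylation (aq. NaOH, then HCl, reflux) should give 5-[13-(3,5-dimethoxy-4-methylphenyl)tridecyl]-2-methylcyclohexane-1,3-dione F5. Dehydrogenation over Pd/C in refluxing mesitylene should aromatise this dione to the resorcinol, and the route is rejoined at 24.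

(c) Step 11. The thiolate may go on to cleave the second ether, or the triphenolate may degrade at 140 °C, so that the mono-ether stage cannot be held on advanced material. The fallback moves the differentiation of the two ring A oxygens ahead of the key step and sets out from alcohol 6. The same thiolate demethylation (NaSEt, DMF, 140 °C, then HCl), now on a simple and recyclable substrate, should give 5-(13-hydroxytridecyl)-3-methoxy-2-methylphenol F6. Selective phenol alkylation (BnBr, K2CO3, acetone) should give 13-[3-(benzyloxy)-5-methoxy-4-methylphenyl]tridecan-1-ol F7. Appel bromination (CBr4, PPh3) should give 1-(benzyloxy)-5-(13-bromotridecyl)-3-methoxy-2-methylbenzene F8. Acetylide alkylation with 8 should give 1-(benzyloxy)-3-methoxy-2-methyl-5-(pentadec-14-yn-1-yl)benzene F9. Dichloroketene cycloaddition (10, Zn–Cu couple) should give 3-{13-[3-(benzyloxy)-5-methoxy-4-methylphenyl]tridecyl}-4,4-dichlorocyclobut-2-en-1-one F10. Zinc dechlorination (Zn, AcOH, TMEDA) should give 3-{13-[3-(benzyloxy)-5-methoxy-4-methylphenyl]tridecyl}cyclobut-2-en-1-one F11. Benzannulation with 18 should give 5-{13-[3-(benzyloxy)-5-methoxy-4-methylphenyl]tridecyl}-2-methyl-3-[(triisopropylsilyl)oxy]phenol F12. Bu4NF (then aq. NH4Cl) should give 5-{13-[3-(benzyloxy)-5-methoxy-4-methylphenyl]tridecyl}-2-methylbenzene-1,3-diol F13. Hydrogenolysis (H2, Pd/C, EtOAc) then removes the benzyl ether, and the route is rejoined at 25.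

Further compounds
F1 | step 13 | 2-bromo-3-[13-(2-bromo-5-methoxy-4-methyl-3,6-dioxocyclohexa-1,4-dien-1-yl)tridecyl]-5-hydroxy-6-methylcyclohexa-2,5-diene-1,4-dione | COC1=C(C)C(=O)C(Br)=C(CCCCCCCCCCCCCC2=C(Br)C(=O)C(C)=C(O)C2=O)C1=O
F2 | step 9 | 14-(3,5-dimethoxy-4-methylphenyl)tetradecanal | O=CCCCCCCCCCCCCCc1cc(OC)c(C)c(OC)c1
F3 | step 9 | (E)-18-(3,5-dimethoxy-4-methylphenyl)octadec-4-en-3-one | CCC(=O)/C=C/CCCCCCCCCCCCCc1cc(OC)c(C)c(OC)c1
F4 | step 9 | methyl 6-[13-(3,5-dimethoxy-4-methylphenyl)tridecyl]-3-methyl-2,4-dioxocyclohexane-1-carboxylate (stereoisomer and enol mixture) | COC(=O)C1C(CCCCCCCCCCCCCc2cc(OC)c(C)c(OC)c2)CC(=O)C(C)C1=O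
F5 | step 9 | 5-[13-(3,5-dimethoxy-4-methylphenyl)tridecyl]-2-methylcyclohexane-1,3-dione | CC1C(=O)CC(CCCCCCCCCCCCCc2cc(OC)c(C)c(OC)c2)CC1=O
F6 | step 11 | 5-(13-hydroxytridecyl)-3-methoxy-2-methylphenol | COc1cc(CCCCCCCCCCCCCO)cc(O)c1C
F7 | step 11 | 13-[3-(benzyloxy)-5-methoxy-4-methylphenyl]tridecan-1-ol | COc1cc(CCCCCCCCCCCCCO)cc(OCc2ccccc2)c1C
F8 | step 11 | 1-(benzyloxy)-5-(13-bromotridecyl)-3-methoxy-2-methylbenzene | COc1cc(CCCCCCCCCCCCCBr)cc(OCc2ccccc2)c1C
F9 | step 11 | 1-(benzyloxy)-3-methoxy-2-methyl-5-(pentadec-14-yn-1-yl)benzene | COc1cc(CCCCCCCCCCCCCC#C)cc(OCc2ccccc2)c1C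
F10 | step 11 | 3-{13-[3-(benzyloxy)-5-methoxy-4-methylphenyl]tridecyl}-4,4-dichlorocyclobut-2-en-1-one | O=C1C=C(CCCCCCCCCCCCCc2cc(OC)c(C)c(OCc3ccccc3)c2)C1(Cl)Cl
F11 | step 11 | 3-{13-[3-(benzyloxy)-5-methoxy-4-methylphenyl]tridecyl}cyclobut-2-en-1-one | O=C1C=C(CCCCCCCCCCCCCc2cc(OC)c(C)c(OCc3ccccc3)c2)C1
F12 | step 11 | 5-{13-[3-(benzyloxy)-5-methoxy-4-methylphenyl]tridecyl}-2-methyl-3-[(triisopropylsilyl)oxy]phenol | COc1cc(CCCCCCCCCCCCCc2cc(O)c(C)c(O[Si](C(C)C)(C(C)C)C(C)C)c2)cc(OCc2ccccc2)c1C
F13 | step 11 | 5-{13-[3-(benzyloxy)-5-methoxy-4-methylphenyl]tridecyl}-2-methylbenzene-1,3-diol | COc1cc(CCCCCCCCCCCCCc2cc(O)c(C)c(O)c2)cc(OCc2ccccc2)c1C
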